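## The problem

The target (21) is an achiral diether in which an anisole ring A (a 2-isopropyl-4-methoxy-5-methylphenoxy group), a pentasubstituted benzene ring B and a 1,4-benzoquinone ring C are joined through two ether oxygens on adjacent carbons of ring B. Ring B is numbered so that C1 carries the ring A oxygen, C2 methyl, C3 methoxy, C4 hydrogen, C5 isopropyl and C6 the ring C oxygen. There is no stereocentre, so the difficulty is positional: five different substituents must be placed around ring B without ambiguity, and the oxygens on C1, C3 and C6 must be told apart as aryl, methyl and quinonyl ethers. Both ether oxygens are crowded. The C1 oxygen lies between the C2 methyl and the C6 oxygen and faces the ortho isopropyl group of ring A; the C6 oxygen lies between C1–O and the C5 isopropyl group and faces the methyl and carbonyl groups of ring C, so a metal-catalysed arylation at either would join two ortho-substituted partners. Ring C is an electrophilic, reducible, base-sensitive quinone and should arrive last, while rings A and B are hydroquinone diethers that strong one-electron oxidants would demethylate, which rules out a late oxidative unmasking of ring C from a dimethyl ether. Rings A and C have the same monoterpenoid carbon skeleton and can be drawn from carvacrol, whereas ring B has to be built. The feature that allows this is the O–C1, Me–C2, O–C3 array of ring B, which is the oxygen–methyl–oxygen pattern of 2-methylcyclohexane-1,3-dione: its vinylogous acid chloride takes up the ring A phenoxide by addition–elimination, C4 is the α-carbon of the dione, C5 and C6 can come from an alkyne, and the two surplus CH2 groups can leave as a C2 fragment.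

## Retrosynthesis

**Ring C off.** The last bond to be made is the one between the quinone carbon and the C6 oxygen of ring B, so 21 goes back to phenol 18 and bromoquinone 20. The quinone carbon is a vinylogous acyl carbon with a leaving group, so this bond can form by addition–elimination under mild base. The neighbouring cut, on the ring B side of the same oxygen, would need a C6-functionalised ring B, an arylation between two doubly ortho-substituted partners and a later change of oxidation level. The cut confines the sensitive quinone to the final step and leaves a stable diaryl ether phenol. The forward reaction asks that the hindered phenoxide of 18 attack the bromine-bearing carbon of 20 faster than it reduces 20 or adds to its unsubstituted position.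

**The ring C piece.** Bromoquinone 20 is traced to bromophenol 19 by oxidative demethylation of a para-methoxyphenol, and 19 to phenol 4 by ortho-bromination. This is preferred to an independent quinone synthesis because 4 is needed for ring A in any case: rings A and C share one carbon skeleton, so one phenol serves both ends of the molecule. The forward bromination must go ortho to the free hydroxyl of 4, between OH and methyl, and not ortho to the methoxy group.

**The oxygens on C6 and C3 of ring B.** Phenol 18 comes from acetate 17, this from methyl ketone 16 by Baeyer–Villiger oxidation, and 16 from silyl ether 14 by exchange of silicon for methyl. The C6–O bond is turned into a C6–acetyl bond because the alkyne that supplies C5 and C6 must carry an acceptor on the carbon that becomes C6; an oxygen there would give an electron-rich ynol ether, mismatched with an electron-rich diene. The C3 oxygen is traced to a silyl ether because it starts as the enol oxygen of a ketone. The forward steps need the aryl group to migrate in preference to methyl and the fluoride-mediated ether exchange to leave the ketone alone.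

**The key cut.** Ring B of 14 is opened across C4–C5 and C1–C6 and the extruded two-carbon bridge is restored, which leads through bicyclic adduct 13 to diene 9 and ynone 12. The alternative of cutting the ring A–O–C1 ether of 14 would require coupling a doubly ortho-substituted phenol with an ortho-isopropyl aryl halide. Cutting ring B instead keeps that oxygen in place and moves its formation into enone chemistry. The simplification is large: a pentasubstituted benzene becomes an acyclic ynone and a cyclohexadiene that is three steps from dione 5. The forward reaction must be regioselective in the cycloaddition and must aromatise only by loss of the bridge.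

**The diene.** Diene 9 is the silyl enol ether of vinylogous aryl ester 7. Ester 7 is cut at the bond between the enone β-carbon and the ring A oxygen into chloroenone 6 and phenol 4, and 6 comes from dione 5. Because 5 is symmetric, chlorination can give only one product, and the hindered C–O bond is formed at an sp2 carbon activated by a carbonyl group. The forward sequence needs kinetic deprotonation of 7 at the α'-methylene so that the silyloxy group ends on the carbon next to the methyl-bearing one.

**The ynone.** Ynone 12 is cut at the acyl–alkynyl bond and comes from 3-methylbut-1-yne (10) by acetylation of its acetylide 11. Nothing simpler is available, and the only demand is that the acetyl donor stop at the ketone stage.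

**The ring A phenol.** Phenol 4 is traced through aryl bromide 3 and methyl ether 2 to carvacrol (1). The carvacrol oxygen becomes the methoxy group, and the new hydroxyl is introduced para to it, next to the isopropyl group. Para-bromination of an anisole and conversion of C–Br to C–OH are both reliable, and the sequence fixes which of the two oxygens is methylated, which a monomethylation of the corresponding hydroquinone would not.

## Roads not taken

**Alternative 1:** Ring B would be cut at C1–C2, C3–C4 and C1–C6 and assembled by a vinylketene–ynol ether benzannulation. Irradiation of diazoketone A1 would trigger a Wolff rearrangement to a vinylketene, which would add ynol ether A2 in a [2+2] sense. Heating would then open the cyclobutenone (4π) and close the dienylketene (6π) to give phenol A3.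
- Merits: two acyclic pieces give a pentasubstituted ring B with full regiocontrol, and the three oxygens arrive already differentiated, as free OH on C1, methyl ether on C3 and benzyl ether on C6. No silyl-to-methyl exchange and no Baeyer–Villiger oxidation are needed, so this road is shorter after ring formation than the chosen one.
- Weak points: the free C1 hydroxyl of A3, flanked by methyl and benzyloxy, must then be arylated with a ring A halide such as 3, which carries an ortho isopropyl group. That is the hindered C–O coupling the chosen plan avoids. A1 is a light- and acid-sensitive β-alkoxy enone diazoketone, A2 is volatile and has to be prepared, and the photochemical step limits scale.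
- Comparison: against the better functional-group economy of A3, the chosen plan sets the fact that both crowded ether bonds are made by addition–elimination at carbonyl-activated sp2 carbons, from bulk starting materials.

**Alternative 2:** Rings B and C would both be cut at C3–C4 and formed together by a twofold cyclobutenone ring expansion. Heating the ether-linked bis(alkenylcyclobutenone) A4 would open both four-membered rings to dienylketenes, whose 6π closures and tautomerisation would give A5, with ring B as a C3 phenol and ring C as a hydroquinone.
- Merits: two rings form in one operation, against one in the chosen plan. The oxygen between rings B and C is in place before either ring is aromatic, so the final phenoxide–quinone coupling of the chosen plan is not needed. Ring C arrives at the hydroquinone level and needs only a mild oxidation.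
- Weak points: A4 is the problem. It joins two different, fully substituted cyclobutenones through an ether between a quaternary sp3 carbon and a vinylic carbon. Its assembly from four-membered ring building blocks needs several regiocontrolled carbonyl additions and ether exchanges, and is much longer than the three steps from 5 to 9. A5 also has three free hydroxyls, and the ring B C3–OH must be methylated in the presence of the ring C hydroquinone, or after its oxidation and thus under base that the quinone tolerates poorly.
- Comparison: the chosen plan closes fewer rings per step, but its key-step precursor is short to make and its C3 and C6 oxygens are distinguished from the start, as silyl ether and as acetyl.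

**Alternative 3:** Ring A would be cut at C5–C6 and C3–C4 and built by a Diels–Alder reaction of aryloxydiene A6 with nitroalkene A7, giving cyclohexene A8 with the nitro group on C4 and methyl on C5.
- Merits: the hindered ring A–O bond starts as an aryl ester made by acylation, the same logic as the vinylogous ester of the chosen plan. A 2-aryloxydiene and a nitroalkene combine with reliable para orientation. A7 is a strong dienophile, so the cycloaddition should run at a far lower temperature than the chosen key step and needs no extrusion.
- Weak points: the effort goes into ring A, whose skeleton can be bought, and ring B, the difficult ring, must still be made with three differentiated oxygens before A6 exists. After the cycloaddition, a Nef reaction, a dehydrogenation to the arene and an O-methylation are needed. Two stereocentres are created only to be destroyed, and the carbonyl methylenation that leads to A6 takes place on a very hindered aryl ester.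
- Comparison: the cycloaddition itself is milder than the chosen key step, but the chosen plan spends its ring construction on the ring that cannot be bought.

Key step: step 8

Remark on the chemistry: 21 has no stereocentre. The only chiral species on the route, bicyclic adduct 13, forms as a racemate and loses both stereocentres on aromatisation. Ether 2 can also be purchased; the route is written from carvacrol so that it rests on a bulk chemical.

## Steps

Step 1
Reactants: 1 carvacrol (5-isopropyl-2-methylphenol)
Product: 2 4-isopropyl-2-methoxy-1-methylbenzene (carvacrol methyl ether)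
Conditions: MeI, K2CO3, acetone, reflux
Reagents that add atoms: iodomethane, CI
Why: Williamson ether synthesis; the phenoxide is alkylated by SN2 at methyl, and nothing else in 1 can react.

Step 2
Reactants: 2 4-isopropyl-2-methoxy-1-methylbenzene
Product: 3 1-bromo-2-isopropyl-4-methoxy-5-methylbenzene
Conditions: NBS, MeCN, 0 °C to rt
Reagents that add atoms: N-bromosuccinimide, O=C1CCC(=O)N1Br
Why: Electrophilic aromatic bromination; methoxy directs para, the only ortho position open to it is wedged between methoxy and isopropyl, and the remaining CH is meta to the donor, so the para position should be attacked.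

Step 3
Reactants: 3 1-bromo-2-isopropyl-4-methoxy-5-methylbenzene
Product: 4 2-isopropyl-4-methoxy-5-methylphenol
Conditions: Pd2(dba)3 (cat.), tBuXPhos (cat.), KOH, 1,4-dioxane/H2O, 100 °C; then aq. HCl
Reagents that add atoms: potassium hydroxide, [K+].[OH-]
Why: Palladium-catalysed hydroxylation of an aryl bromide (C–O cross-coupling with hydroxide); zerovalent palladium inserts into the C–Br bond and the bulky biarylphosphine favours reductive elimination of the phenol over a second arylation.

Step 4
Reactants: 5 2-methylcyclohexane-1,3-dione
Product: 6 3-chloro-2-methylcyclohex-2-en-1-one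
Conditions: (COCl)2, DMF (cat.), CH2Cl2, 0 °C to rt
Reagents that add atoms: oxalyl chloride, ClC(=O)C(=O)Cl
Why: Conversion of a vinylogous acid into its vinylogous acid chloride through Vilsmeier-type activation of the enol; 5 is symmetric, so only one chloroenone can form.

Step 5
Reactants: 6 3-chloro-2-methylcyclohex-2-en-1-one; 4 2-isopropyl-4-methoxy-5-methylphenol
Product: 7 3-(2-isopropyl-4-methoxy-5-methylphenoxy)-2-methylcyclohex-2-en-1-one
Conditions: K2CO3, DMF, 60 °C
Reagents that add atoms: none
Why: Addition–elimination (vinylogous acyl substitution): the phenoxide adds to the β-carbon of the chloroenone and chloride leaves from the enolate, so the hindered ring A–O bond forms without a metal-mediated arylation.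

Step 6
Reactants: 7 3-(2-isopropyl-4-methoxy-5-methylphenoxy)-2-methylcyclohex-2-en-1-one
Product: 9 4-(2-isopropyl-4-methoxy-5-methylphenoxy)-3-methyl-2-(tert-butyldimethylsilyloxy)cyclohexa-1,3-diene, via lithium dienolate 8 (not isolated)
Conditions: LiN(iPr)2, THF, −78 °C; then TBSCl, DMPU, −78 to 0 °C; non-aqueous work-up (pentane, filtration)
Reagents that add atoms: tert-butyldimethylsilyl chloride, CC(C)(C)[Si](C)(C)Cl
Why: Kinetic α'-deprotonation of a vinylogous ester followed by O-silylation of the cross-conjugated enolate; the γ-methylene is kinetically less acidic, so the 1-aryloxy-3-silyloxy diene should result, and the tert-butyldimethylsilyl enol ether is robust enough to be handled without chromatography on acidic media.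

Step 7
Reactants: 10 3-methylbut-1-yne
Product: 12 5-methylhex-3-yn-2-one, via lithium 3-methylbutynide 11 (not isolated)
Conditions: n-BuLi, THF, −78 °C; then MeC(O)N(OMe)Me, −78 to 0 °C; cold aq. HCl (1 M)
Reagents that add atoms: N-methoxy-N-methylacetamide, CC(=O)N(C)OC
Why: Weinreb ketone synthesis; the chelated tetrahedral adduct of the acetylide persists until the acidic quench, which prevents a second addition and keeps the liberated amine from adding to the ynone.

Step 8
Reactants: 9 4-(2-isopropyl-4-methoxy-5-methylphenoxy)-3-methyl-2-(tert-butyldimethylsilyloxy)cyclohexa-1,3-diene; 12 5-methylhex-3-yn-2-one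
Product: 14 1-[2-(2-isopropyl-4-methoxy-5-methylphenoxy)-4-(tert-butyldimethylsilyloxy)-6-isopropyl-3-methylphenyl]ethanone, via bicyclo[2.2.2]octadiene adduct 13 (not isolated)
Conditions: 12 (2 equiv), BHT (cat.), o-xylene, sealed tube, 140 °C, then 180 °C
Reagents that add atoms: none
Why: Thermal [4+2] cycloaddition of the ring-locked s-cis 1-aryloxy-3-silyloxy diene 9 to the electron-poor triple bond of 12 should give bicyclo[2.2.2]octa-2,5-diene 13, and at the higher temperature a retro-[4+2] reaction should expel the saturated two-carbon bridge as ethylene, made irreversible by the gain of aromaticity (Alder–Rickert reaction). The closest known reaction type is the Alder–Rickert arene synthesis from 1-alkoxy-3-silyloxycyclohexa-1,3-dienes and acetylenic ketones or esters, the only change being aryloxy for alkoxy. Ring B is closed by this intermolecular cycloaddition, which forms C4–C5 and C1–C6 suprafacially on both partners, and it becomes benzenoid when the bridge leaves. No stereocentre survives, because the two bridgehead centres of racemic 13 are tied to each other by the bicycle and both become sp2 carbons of 14. The selectivity needed is regiochemical: the silyloxy group directly and the aryloxy group through the diene both raise the HOMO coefficient at the unsubstituted diene terminus (future C4), which therefore bonds to the β-carbon of the ynone, placing isopropyl on C5 and acetyl on C6 beside the aryloxy carbon. Since the aryloxy carbon is a bridgehead of 13, elimination of phenol 4 is geometrically impossible and the adduct can aromatise only by losing the C2 bridge, so the ring A oxygen is retained. The enol silyl ether ends as an aryl silyl ether that tolerates the temperature, and BHT with a base-washed vessel should hold back radical polymerisation of 12 and acid-induced hydrolysis of 9.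

Step 9
Reactants: 14 1-[2-(2-isopropyl-4-methoxy-5-methylphenoxy)-4-(tert-butyldimethylsilyloxy)-6-isopropyl-3-methylphenyl]ethanone
Product: 16 1-[2-(2-isopropyl-4-methoxy-5-methylphenoxy)-6-isopropyl-4-methoxy-3-methylphenyl]ethanone, via cesium phenoxide 15 (not isolated)
Conditions: CsF, MeI, DMF, rt
Reagents that add atoms: iodomethane, CI
Why: Fluoride cleavage of the aryl silyl ether gives a cesium phenoxide that is methylated in the same flask (Williamson ether synthesis); the doubly ortho-substituted methyl ketone is not enolised by fluoride to any useful extent.

Step 10
Reactants: 16 1-[2-(2-isopropyl-4-methoxy-5-methylphenoxy)-6-isopropyl-4-methoxy-3-methylphenyl]ethanone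
Product: 17 2-(2-isopropyl-4-methoxy-5-methylphenoxy)-6-isopropyl-4-methoxy-3-methylphenyl acetate
Conditions: mCPBA, NaHCO3, CH2Cl2, 0 °C to rt
Reagents that add atoms: 3-chloroperoxybenzoic acid, OOC(=O)c1cccc(Cl)c1
Why: Baeyer–Villiger oxidation; the aryl group carries a para methoxy and an ortho aryloxy donor and is twisted out of conjugation with the carbonyl, so it should migrate in preference to methyl and place oxygen on C6.

Step 11
Reactants: 17 2-(2-isopropyl-4-methoxy-5-methylphenoxy)-6-isopropyl-4-methoxy-3-methylphenyl acetate
Product: 18 2-(2-isopropyl-4-methoxy-5-methylphenoxy)-6-isopropyl-4-methoxy-3-methylphenol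
Conditions: K2CO3 (0.3 equiv), MeOH, rt; then aq. NH4Cl
Reagents that add atoms: none
Why: Base-catalysed transesterification (methanolysis) of an aryl acetate; the phenoxide is a good leaving group and the ether bonds are inert.

Step 12
Reactants: 4 2-isopropyl-4-methoxy-5-methylphenol
Product: 19 2-bromo-6-isopropyl-4-methoxy-3-methylphenol
Conditions: NBS, CH2Cl2, −20 to 0 °C, dark
Reagents that add atoms: N-bromosuccinimide, O=C1CCC(=O)N1Br
Why: Electrophilic ortho-bromination of a phenol; the free hydroxyl is the stronger director and its open ortho position, between OH and methyl, is less crowded than the position between methoxy and isopropyl.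

Step 13
Reactants: 19 2-bromo-6-isopropyl-4-methoxy-3-methylphenol
Product: 20 3-bromo-5-isopropyl-2-methylcyclohexa-2,5-diene-1,4-dione
Conditions: PhI(OAc)2, MeCN/H2O, 0 °C
Reagents that add atoms: water, O
Why: Oxidative demethylation of a para-methoxyphenol by a trivalent iodine reagent; ligand exchange at the phenol oxygen, attack of water at the methoxy-bearing carbon and loss of methanol from the hemiketal give the quinone, with bromine on the methyl-bearing double bond.

Step 14
Reactants: 18 2-(2-isopropyl-4-methoxy-5-methylphenoxy)-6-isopropyl-4-methoxy-3-methylphenol; 20 3-bromo-5-isopropyl-2-methylcyclohexa-2,5-diene-1,4-dione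
Product: 21 3-[2-(2-isopropyl-4-methoxy-5-methylphenoxy)-6-isopropyl-4-methoxy-3-methylphenoxy]-5-isopropyl-2-methylcyclohexa-2,5-diene-1,4-dione (CNP0335608.0)
Conditions: Cs2CO3, MeCN, 0 °C to rt, argon, dark
Reagents that add atoms: none
Why: Addition–elimination on a haloquinone; the phenoxide adds to the bromine-bearing carbon, which is β to the far carbonyl, and the enolate expels bromide to restore the quinone with the aryloxy group beside the methyl group.

## Compound list

1 | carvacrol (5-isopropyl-2-methylphenol) | Cc1ccc(C(C)C)cc1O | starting material
2 | 4-isopropyl-2-methoxy-1-methylbenzene | COc1cc(C(C)C)ccc1C | intermediate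
3 | 1-bromo-2-isopropyl-4-methoxy-5-methylbenzene | COc1cc(C(C)C)c(Br)cc1C | intermediate
4 | 2-isopropyl-4-methoxy-5-methylphenol | COc1cc(C(C)C)c(O)cc1C | intermediate
5 | 2-methylcyclohexane-1,3-dione | CC1C(=O)CCCC1=O | starting material
6 | 3-chloro-2-methylcyclohex-2-en-1-one | CC1=C(Cl)CCCC1=O | intermediate
7 | 3-(2-isopropyl-4-methoxy-5-methylphenoxy)-2-methylcyclohex-2-en-1-one | CC1=C(Oc2cc(C)c(OC)cc2C(C)C)CCCC1=O | intermediate
8 | lithium 5-(2-isopropyl-4-methoxy-5-methylphenoxy)-6-methylcyclohexa-1,5-dien-1-olate (formed in situ) | [Li+].[O-]C1=CCCC(Oc2cc(C)c(OC)cc2C(C)C)=C1C | intermediate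
9 | 4-(2-isopropyl-4-methoxy-5-methylphenoxy)-3-methyl-2-(tert-butyldimethylsilyloxy)cyclohexa-1,3-diene | CC1=C(Oc2cc(C)c(OC)cc2C(C)C)CCC=C1O[Si](C)(C)C(C)(C)C | intermediate
10 | 3-methylbut-1-yne | C#CC(C)C | starting material
11 | lithium 3-methylbut-1-yn-1-ide (formed in situ) | [Li]C#CC(C)C | intermediate
12 | 5-methylhex-3-yn-2-one | CC(=O)C#CC(C)C | intermediate
13 | racemic 1-[1-(2-isopropyl-4-methoxy-5-methylphenoxy)-5-(tert-butyldimethylsilyloxy)-3-isopropyl-6-methylbicyclo[2.2.2]octa-2,5-dien-2-yl]ethanone (formed in situ; bridgehead centres mutually fixed by the bicycle, drawn without descriptors) | CC(=O)C1=C(C(C)C)C2CCC1(Oc3cc(C)c(OC)cc3C(C)C)C(C)=C2O[Si](C)(C)C(C)(C)C | intermediate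
14 | 1-[2-(2-isopropyl-4-methoxy-5-methylphenoxy)-4-(tert-butyldimethylsilyloxy)-6-isopropyl-3-methylphenyl]ethanone | CC(=O)c1c(C(C)C)cc(O[Si](C)(C)C(C)(C)C)c(C)c1Oc1cc(C)c(OC)cc1C(C)C | intermediate
15 | cesium 4-acetyl-3-(2-isopropyl-4-methoxy-5-methylphenoxy)-5-isopropyl-2-methylphenolate (formed in situ) | [Cs+].CC(=O)c1c(C(C)C)cc([O-])c(C)c1Oc1cc(C)c(OC)cc1C(C)C | intermediate
16 | 1-[2-(2-isopropyl-4-methoxy-5-methylphenoxy)-6-isopropyl-4-methoxy-3-methylphenyl]ethanone | CC(=O)c1c(C(C)C)cc(OC)c(C)c1Oc1cc(C)c(OC)cc1C(C)C | intermediate
17 | 2-(2-isopropyl-4-methoxy-5-methylphenoxy)-6-isopropyl-4-methoxy-3-methylphenyl acetate | CC(=O)Oc1c(C(C)C)cc(OC)c(C)c1Oc1cc(C)c(OC)cc1C(C)C | intermediate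
18 | 2-(2-isopropyl-4-methoxy-5-methylphenoxy)-6-isopropyl-4-methoxy-3-methylphenol | Oc1c(C(C)C)cc(OC)c(C)c1Oc1cc(C)c(OC)cc1C(C)C | intermediate
19 | 2-bromo-6-isopropyl-4-methoxy-3-methylphenol | Oc1c(Br)c(C)c(OC)cc1C(C)C | intermediate
20 | 3-bromo-5-isopropyl-2-methylcyclohexa-2,5-diene-1,4-dione | CC1=C(Br)C(=O)C(C(C)C)=CC1=O | intermediate
21 | 3-[2-(2-isopropyl-4-methoxy-5-methylphenoxy)-6-isopropyl-4-methoxy-3-methylphenoxy]-5-isopropyl-2-methylcyclohexa-2,5-diene-1,4-dione (CNP0335608.0) | COc1cc(C(C)C)c(Oc2c(C)c(OC)cc(C(C)C)c2OC2=C(C)C(=O)C=C(C(C)C)C2=O)cc1C | target

## Step count and least certain steps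

Total: 14 steps. Longest linear sequence: 10 steps (steps 1, 2, 3, 5, 6, 8, 9, 10, 11, 14). The branches are steps 4 and 7 (one step each) and steps 12–13 (two steps from 4).

**Step 8 (key step).** The acetyl-bearing alkyne carbon must bond to the fully substituted, aryloxy-bearing diene terminus, so the cycloaddition may be slow. That would give time for thermal 1,5-hydrogen shifts in the diene, which scramble the substitution pattern, for loss of the silyl group back to 7, or for polymerisation of the ynone before ethylene is expelled.

The fallback replaces the ketone by a smaller and more electrophilic aldehyde acceptor. It sets out from 10 and 9 and returns at 14.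
- Alkyne 10 would be lithiated (n-BuLi, THF) and formylated with DMF, with a buffered quench, to give 4-methylpent-2-ynal F1.
- Heating 9 with F1 in toluene should give 2-(2-isopropyl-4-methoxy-5-methylphenoxy)-4-(tert-butyldimethylsilyloxy)-6-isopropyl-3-methylbenzaldehyde F3 by the same cycloaddition and extrusion, through the racemic bicyclo[2.2.2]octadiene-2-carbaldehyde adduct F2.
- Addition of MeMgBr to F3 (THF, −78 °C) would give racemic 1-[2-(2-isopropyl-4-methoxy-5-methylphenoxy)-4-(tert-butyldimethylsilyloxy)-6-isopropyl-3-methylphenyl]ethanol F4.
- Oxidation of F4 with Dess–Martin periodinane would deliver 14.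

**Step 14.** The electron-rich, doubly ortho-substituted phenoxide may transfer an electron to the quinone instead of adding to it, may add at the unsubstituted quinone carbon, or may react so slowly that the base degrades 20.

The fallback forms the ether at the arene oxidation level and oxidises afterwards. It sets out from 19 and 18 and returns at 21.
- Phenol 19 would be benzylated (BnBr, K2CO3, DMF) to 2-(benzyloxy)-3-bromo-1-isopropyl-5-methoxy-4-methylbenzene F5.
- Ullmann-type coupling of F5 with 18 (CuI, picolinic acid, K3PO4, DMSO, 100 °C) would give benzyl ether F6, 1-(benzyloxy)-2-[2-(2-isopropyl-4-methoxy-5-methylphenoxy)-6-isopropyl-4-methoxy-3-methylphenoxy]-6-isopropyl-4-methoxy-3-methylbenzene. This coupling is itself demanding, since both partners are ortho-disubstituted.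
- Hydrogenolysis (H2, Pd/C, EtOAc) would give phenol F7, 2-[2-(2-isopropyl-4-methoxy-5-methylphenoxy)-6-isopropyl-4-methoxy-3-methylphenoxy]-6-isopropyl-4-methoxy-3-methylphenol.
- Oxidation with PhI(OAc)2 in aqueous MeCN, which engages only the ring bearing the free hydroxyl, would give 21.

**Step 10.** Formation of the peracid adduct at a ketone flanked by aryloxy and isopropyl groups may be slow, and the peracid may then start to oxidise the electron-rich rings A and B.

The fallback changes the mechanism from acyl migration to a cationic hydroperoxide rearrangement. It sets out from 16 and returns at 18.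
- Reduction with LiAlH4 (THF, 0 °C) would give racemic 1-[2-(2-isopropyl-4-methoxy-5-methylphenoxy)-6-isopropyl-4-methoxy-3-methylphenyl]ethanol F8.
- Treatment of F8 with H2O2 and a catalytic acid (TsOH·H2O, MeCN) should form the benzylic hydroperoxide and trigger a Hock rearrangement, in which the electron-rich aryl group migrates to oxygen and acetaldehyde is lost, giving 18 directly.

**Step 3.** Oxidative addition to the electron-rich, ortho-isopropyl bromide may be sluggish, and the phenoxide product may be arylated a second time or the bromide reduced.

The fallback avoids catalysis. It sets out from 3 and returns at 4.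
- Bromine–lithium exchange (n-BuLi, THF, −78 °C), quenching with B(OMe)3 and acidic work-up would give (2-isopropyl-4-methoxy-5-methylphenyl)boronic acid F9.
- Oxidation of F9 with H2O2 and NaOH would give 4.

## Further compounds

F1 | step 8 | 4-methylpent-2-ynal | CC(C)C#CC=O
F2 | step 8 | racemic 1-(2-isopropyl-4-methoxy-5-methylphenoxy)-5-(tert-butyldimethylsilyloxy)-3-isopropyl-6-methylbicyclo[2.2.2]octa-2,5-diene-2-carbaldehyde (formed in situ, drawn without descriptors) | O=CC1=C(C(C)C)C2CCC1(Oc3cc(C)c(OC)cc3C(C)C)C(C)=C2O[Si](C)(C)C(C)(C)C
F3 | step 8 | 2-(2-isopropyl-4-methoxy-5-methylphenoxy)-4-(tert-butyldimethylsilyloxy)-6-isopropyl-3-methylbenzaldehyde | O=Cc1c(C(C)C)cc(O[Si](C)(C)C(C)(C)C)c(C)c1Oc1cc(C)c(OC)cc1C(C)C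
F4 | step 8 | racemic 1-[2-(2-isopropyl-4-methoxy-5-methylphenoxy)-4-(tert-butyldimethylsilyloxy)-6-isopropyl-3-methylphenyl]ethanol | CC(O)c1c(C(C)C)cc(O[Si](C)(C)C(C)(C)C)c(C)c1Oc1cc(C)c(OC)cc1C(C)C
F5 | step 14 | 2-(benzyloxy)-3-bromo-1-isopropyl-5-methoxy-4-methylbenzene | COc1cc(C(C)C)c(OCc2ccccc2)c(Br)c1C
F6 | step 14 | 1-(benzyloxy)-2-[2-(2-isopropyl-4-methoxy-5-methylphenoxy)-6-isopropyl-4-methoxy-3-methylphenoxy]-6-isopropyl-4-methoxy-3-methylbenzene | COc1cc(C(C)C)c(Oc2c(C)c(OC)cc(C(C)C)c2Oc3c(C)c(OC)cc(C(C)C)c3OCc4ccccc4)cc1C
F7 | step 14 | 2-[2-(2-isopropyl-4-methoxy-5-methylphenoxy)-6-isopropyl-4-methoxy-3-methylphenoxy]-6-isopropyl-4-methoxy-3-methylphenol | COc1cc(C(C)C)c(Oc2c(C)c(OC)cc(C(C)C)c2Oc3c(C)c(OC)cc(C(C)C)c3O)cc1C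
F8 | step 10 | racemic 1-[2-(2-isopropyl-4-methoxy-5-methylphenoxy)-6-isopropyl-4-methoxy-3-methylphenyl]ethanol | CC(O)c1c(C(C)C)cc(OC)c(C)c1Oc1cc(C)c(OC)cc1C(C)C
F9 | step 3 | (2-isopropyl-4-methoxy-5-methylphenyl)boronic acid | COc1cc(C(C)C)c(B(O)O)cc1C
A1 | alternative 1 | (E)-4-(benzyloxy)-1-diazo-3-isopropylbut-3-en-2-one | [N-]=[N+]=CC(=O)/C(C(C)C)=C/OCc1ccccc1
A2 | alternative 1 | 1-methoxypropyne | COC#CC
A3 | alternative 1 | 6-(benzyloxy)-5-isopropyl-3-methoxy-2-methylphenol | COc1cc(C(C)C)c(OCc2ccccc2)c(O)c1C
A4 | alternative 2 | 3-(2-isopropyl-4-methoxy-5-methylphenoxy)-2-methyl-4-(3-methylbut-1-en-2-yl)-4-{[4-hydroxy-2-methyl-4-(3-methylbut-1-en-2-yl)-3-oxocyclobut-1-en-1-yl]oxy}cyclobut-2-en-1-one (diastereomer mixture, stereocentres not defined) | CC1=C(Oc2cc(C)c(OC)cc2C(C)C)C(OC3=C(C)C(=O)C3(O)C(=C)C(C)C)(C(=C)C(C)C)C1=O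
A5 | alternative 2 | 2-[2-(2-isopropyl-4-methoxy-5-methylphenoxy)-4-hydroxy-6-isopropyl-3-methylphenoxy]-6-isopropyl-3-methylbenzene-1,4-diol | COc1cc(C(C)C)c(Oc2c(C)c(O)cc(C(C)C)c2Oc2c(C)c(O)cc(C(C)C)c2O)cc1C
A6 | alternative 3 | 2-[3-isopropyl-5-methoxy-2-(methoxymethoxy)-6-methylphenoxy]-3-isopropylbuta-1,3-diene | C=C(Oc1c(C)c(OC)cc(C(C)C)c1OCOC)C(=C)C(C)C
A7 | alternative 3 | (E)-1-nitropropene | C/C=C/[N+](=O)[O-]
A8 | alternative 3 | racemic trans-1-[3-isopropyl-5-methoxy-2-(methoxymethoxy)-6-methylphenoxy]-2-isopropyl-5-methyl-4-nitrocyclohex-1-ene (one enantiomer drawn) | C[C@H]1CC(Oc2c(C)c(OC)cc(C(C)C)c2OCOC)=C(C(C)C)C[C@@H]1[N+](=O)[O-]
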